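(All constants are those of an exercise; the result is computed.)

The nucleophile in this flask is wanted by the electrophile and by itself, and just after the start the coupling uses it 0.38 times as fast as self-condensation does, which is slower.

electrophile 0.26 M; nucleophile 0.234 M; free base 0.780 M; time 80 min

* part of the electrophile that has reacted at 80 min
* share of free nucleophile in free nucleophile and protonated nucleophile together, at 80 min

    nucleophile + acid set free ⇌ protonated nucleophile, settled at all times (K1 = 10000 L mol⁻¹)
    nucleophile + target ⇌ idle adduct, settled at all times (K2 = 4.6 L mol⁻¹)
    2 nucleophile → self-condensation product (k3 = 0.025 L mol⁻¹ s⁻¹)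
    target ⇌ isomer of the product (K4 = 0.52, k4 = 1.6 × 10⁻⁴ s⁻¹)
    electrophile + nucleophile → acid set free + target (k5 = 0.017 L mol⁻¹ s⁻¹)
    acid set free + free base ⇌ salt of the base (K6 = 4.8 L mol⁻¹, k6 = 0.094 L mol⁻¹ s⁻¹)

While free nucleophile lasts it takes the acid set free ahead of the free base, its equilibrium constant times concentration of 2300 standing far above the base's 3.7, so each coupling costs two nucleophiles, and each self-condensation costs two as well. Dividing the rates, with a the electrophile charge, b the nucleophile charge, kc the coupling constant and ks the self-condensation constant, holding the electrophile at a and integrating down to zero free nucleophile, gives the burst yield X = (kc·a/2ks)·ln(1 + ks·b/(kc·a)), the electrophile coupled in the early rush, 0.0745 M here, or 28.7 % of the charge. After the burst the protonated nucleophile is the resting state, and I compute the correction u, the electrophile coupled after the burst, holding the protonated nucleophile at X: these further couplings add excess acid 2u, of which, with the salt of the base taken at balance, the acid set free keeps the part 1/G, where G = 1 + K6·[free base], so the free nucleophile falls as 1/u and u grows with the root of time, u = √(kc(a−X)·G·X·t/K1) = 0.0231 M. I therefore expect 37.6 % reacted, and a free share G/(2K1·u) = 1.03 %.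

The forecast gives 37 % and 1.1 %, holding that “the free nucleophile collapses within a few hundred seconds”. The simulation gives 35.0 % and 1.26 %.

In this flask 27.5 % of the electrophile has been used by 8.00 min, beside my burst yield of 28.7 %, and the coupling beyond X at 80 min comes to 0.0164 M, less than my u of 0.0231 M.

With 1.0 M of electrophile, the same reckoning gives X = 0.101 M and u = 0.0592 M, so 16.0 % reacted; that neighbour flask gives 14.6 %.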